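Plan
1. Numbering (halimane): ring A = C1–C5 + C10 (C3 ketone; C4 quaternary with CH3 and the acyloxymethyl carbon C19), ring B = C5–C10 (C6 OH, C8 CH3, C9 quaternary), alkene C5=C10 at the ring fusion, side chain C11–C16.
2. Cuts: the C19–O ester bond; C12–C13 (butenolide) back to a vinyl group on C9; then ring A at C1–C10 and C3–C4, leaving a ring B cyclohexene with a propanoate arm on C5 plus an acrylate (C1–C2–C3).
3. Enabling feature: C4 carries C19, so with C19 at the carboxyl level the array C4–C5=C10 is an ester dienolate, nucleophilic at C10 (γ) and C4 (α), matched by an acrylate electrophilic at C1 and C3. One vinylogous Michael/Dieckmann cascade then closes ring A, forms the C3 ketone and the C4 quaternary center and keeps the alkene at C5=C10.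
4. Forward order: ring B by an enantioselective Diels–Alder reaction, α-iodination, CBS reduction, Reformatsky–Negishi coupling of the propanoate arm, ring A annulation, then C19 reduction, acylation, C3 reoxidation, B-alkyl Suzuki coupling to the butenolide, desilylation.
5. Stereochemistry: C8 and C9 from the E-enal and the chiral Lewis acid, C6 from the CBS catalyst, C4 from the pseudoaxial C6 silyloxy group during ring closure.
6. Helpers removed later: carboxyl oxidation level at C19 as its tert-butyl ester (step 9), silyl ethers on O6 and the phenol (step 14), the vinyl group as latent side chain (step 13).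

Key step: step 8

Remark: halimane numbering is used for the skeleton carbons in all intermediates; α/β refer to the target drawn with ring A on the left (C6–O and 4-CH3 α; 8-CH3, 9-CH3 and C19 β).
Remark: the enantiomer of the chromium catalyst that gives 3 in the absolute configuration shown is the one used in step 1.

Step 1
Reactants: 1 (E)-2-methylbut-2-enal; 2 (E)-3-(tert-butyldimethylsilyloxy)-N,N-dimethylbuta-1,3-dien-1-amine
Product: 3 (1R,2S,6S)-4-(tert-butyldimethylsilyloxy)-2-(dimethylamino)-1,6-dimethylcyclohex-3-ene-1-carbaldehyde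
Conditions: (salen)CrSbF6 {[N,N′-bis(3,5-di-tert-butylsalicylidene)-trans-cyclohexane-1,2-diamine]chromium hexafluoroantimonate, trivalent chromium} (5 mol%, its enantiomer chosen for the (1R,2S,6S) product), 4 Å MS, CH2Cl2, −40 °C
Reagents that add atoms: none
Why: Lewis-acid-catalysed Diels–Alder reaction of a 1-amino-3-siloxy diene with an α-substituted enal, in which the CH2 terminus of 2 bonds to the β-carbon of 1, the E geometry of 1 places the two methyl groups cis (C8/C9) and the chiral chromium Lewis acid should select the enal face and so set both centers in the absolute sense (the amino-bearing center is removed in step 3).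

Step 2
Reactants: 3 (1R,2S,6S)-4-(tert-butyldimethylsilyloxy)-2-(dimethylamino)-1,6-dimethylcyclohex-3-ene-1-carbaldehyde
Product: 4 (1S,5S,6R)-3-(tert-butyldimethylsilyloxy)-6-ethenyl-N,N,5,6-tetramethylcyclohex-2-en-1-amine
Conditions: Ph3PCH3Br, KHMDS, THF, 0 °C → rt
Reagents that add atoms: methyltriphenylphosphonium bromide, C[P+](c1ccccc1)(c1ccccc1)c1ccccc1.[Br-]
Why: Wittig methylenation of the neopentyl aldehyde converts the formyl group into the vinyl group (C11=C12) without touching the silyl enol ether or the allylic amine.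

Step 3
Reactants: 4 (1S,5S,6R)-3-(tert-butyldimethylsilyloxy)-6-ethenyl-N,N,5,6-tetramethylcyclohex-2-en-1-amine
Product: 5 (4R,5S)-4-ethenyl-4,5-dimethylcyclohex-2-en-1-one
Conditions: aq HF, MeCN, 0 °C → rt
Reagents that add atoms: none
Why: Acid cleavage of the silyl enol ether to the β-amino ketone followed by β-elimination of dimethylamine (E1cB) unveils the 4,4-disubstituted cyclohexenone.

Step 4
Reactants: 5 (4R,5S)-4-ethenyl-4,5-dimethylcyclohex-2-en-1-one
Product: 6 (4R,5S)-4-ethenyl-2-iodo-4,5-dimethylcyclohex-2-en-1-one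
Conditions: I2, pyridine, CH2Cl2, 0 °C → rt
Reagents that add atoms: iodine, II
Why: α-Iodination of the enone by conjugate addition of pyridine, iodination of the enolate and elimination installs the C5 handle for cross-coupling.

Step 5
Reactants: 6 (4R,5S)-4-ethenyl-2-iodo-4,5-dimethylcyclohex-2-en-1-one
Product: 7 (1S,4R,5S)-4-ethenyl-2-iodo-4,5-dimethylcyclohex-2-en-1-ol
Conditions: (R)-2-methyl-CBS-oxazaborolidine (0.2 equiv), catecholborane, toluene, −78 °C
Reagents that add atoms: none
Why: CBS reduction, in which the (R)-oxazaborolidine differentiates the iodoalkenyl (large) and methylene (small) flanks of the ketone and should deliver hydride to give the (1S)-carbinol, sets C6 (oxygen trans to both ring methyl groups) under reagent control.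

Step 6
Reactants: 7 (1S,4R,5S)-4-ethenyl-2-iodo-4,5-dimethylcyclohex-2-en-1-ol
Product: 8 tert-butyl{[(1S,4R,5S)-4-ethenyl-2-iodo-4,5-dimethylcyclohex-2-en-1-yl]oxy}dimethylsilane
Conditions: TBSCl, imidazole, DMF, rt
Reagents that add atoms: tert-butyldimethylsilyl chloride, CC(C)(C)[Si](C)(C)Cl
Why: Silylation of the secondary allylic alcohol gives the ether that later directs the C4 configuration.

Step 7
Reactants: 8 tert-butyl{[(1S,4R,5S)-4-ethenyl-2-iodo-4,5-dimethylcyclohex-2-en-1-yl]oxy}dimethylsilane; 9 tert-butyl 2-bromopropanoate (racemic)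
Product: 11 tert-butyl (2RS)-2-[(3R,4S,6S)-6-(tert-butyldimethylsilyloxy)-3-ethenyl-3,4-dimethylcyclohex-1-en-1-yl]propanoate, via Reformatsky reagent 10 (not isolated)
Conditions: 9, Zn dust (TMSCl-activated), THF, rt; then 8, Pd(dba)2 (5 mol%), P(t-Bu)3 (10 mol%), THF, rt → 50 °C
Reagents that add atoms: none
Why: Reformatsky reagent formation and palladium-catalysed Negishi-type coupling of the zinc ester enolate with the alkenyl iodide attach the propanoate arm at C5 with the double bond fixed at C5=C10, the new α-stereocenter being formed as a mixture that is erased in step 8.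

Step 8
Reactants: 11 tert-butyl (2RS)-2-[(3R,4S,6S)-6-(tert-butyldimethylsilyloxy)-3-ethenyl-3,4-dimethylcyclohex-1-en-1-yl]propanoate; 12 methyl acrylate
Product: 14 tert-butyl (1R,5R,6S,8S)-8-(tert-butyldimethylsilyloxy)-5-ethenyl-1,5,6-trimethyl-2-oxo-1,2,3,4,5,6,7,8-octahydronaphthalene-1-carboxylate, via Michael adduct enolate 13 (not isolated)
Conditions: LDA (1.05 equiv), THF, −78 °C; 12 (1.1 equiv, slow addition), −78 → 0 °C; aq NH4Cl
Reagents that add atoms: none
Why: Proposed new method: LDA removes the doubly activated C4–H (α to the ester, allylic) to give the ester dienolate spanning C4–C5=C10, its γ-carbon C10 adds to 12 (vinylogous Michael addition), the arm enolate so formed takes up H10 through a six-centre proton shift to its oxygen and thereby regenerates the dienolate, which acylates at C4 on the methyl ester (Dieckmann-type Claisen closure, loss of methoxide) and leaves the double bond at C5=C10. The closest known reaction types are the Michael–Claisen [3+3] annulation of ketone enolates with acrylates and the Michael–Dieckmann annulation of toluate anions (Staunton–Weinreb annulation); the use of an α,γ-dinucleophilic ester dienolate as the three-carbon partner is the unprecedented part. Ring A closes in the 6-(enolexo)-exo-trig mode. The single new stereocenter C4 is controlled by the pseudoaxial C6 silyloxy group: in the cyclising rotamer the enolate is twisted out of the C5=C10 plane, the bulky ester arm turns to the face opposite OTBS and the small methyl group to the same face, which is the relation in the target (4-CH3 cis to 6-O). The step needs γ- rather than α-attack on the acrylate, enolisation of the adduct toward C10 and not C6, and acylation by C4 rather than attack of the arm enolate on C19: the first should follow because α-addition at the fully substituted C4 is reversible and only the γ-adduct can close, the second because H10 lies within reach of the arm enolate while C6–H sits on the other ring face under the silyl ether, and the third because the ester on C19 is tert-butyl.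

Step 9
Reactants: 14 tert-butyl (1R,5R,6S,8S)-8-(tert-butyldimethylsilyloxy)-5-ethenyl-1,5,6-trimethyl-2-oxo-1,2,3,4,5,6,7,8-octahydronaphthalene-1-carboxylate
Product: 15 (1S,2RS,5R,6S,8S)-8-(tert-butyldimethylsilyloxy)-5-ethenyl-1-(hydroxymethyl)-1,5,6-trimethyl-1,2,3,4,5,6,7,8-octahydronaphthalen-2-ol
Conditions: LiAlH4, THF, 0 → 40 °C; Rochelle salt work-up
Reagents that add atoms: none
Why: LiAlH4 reduction of the hindered tert-butyl ester to the C19 primary alcohol and of the C3 ketone (epimer mixture, reoxidised in step 12), under conditions that leave the silyl ether and both alkenes intact.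

Step 10
Reactants: 16 3-(4-hydroxyphenyl)propanoic acid
Product: 18 3-[4-(tert-butyldimethylsilyloxy)phenyl]propanoic acid, via bis-silyl derivative 17 (not isolated)
Conditions: TBSCl (2.2 equiv), imidazole, DMF, rt; then AcOH–THF–H2O, rt
Reagents that add atoms: tert-butyldimethylsilyl chloride, CC(C)(C)[Si](C)(C)Cl
Why: Silylation of both acidic hydroxyl groups followed by selective hydrolysis of the labile silyl ester frees the carboxylic acid with the phenol protected.

Step 11
Reactants: 15 (1S,2RS,5R,6S,8S)-8-(tert-butyldimethylsilyloxy)-5-ethenyl-1-(hydroxymethyl)-1,5,6-trimethyl-1,2,3,4,5,6,7,8-octahydronaphthalen-2-ol; 18 3-[4-(tert-butyldimethylsilyloxy)phenyl]propanoic acid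
Product: 19 [(1S,2RS,5R,6S,8S)-8-(tert-butyldimethylsilyloxy)-5-ethenyl-2-hydroxy-1,5,6-trimethyl-1,2,3,4,5,6,7,8-octahydronaphthalen-1-yl]methyl 3-[4-(tert-butyldimethylsilyloxy)phenyl]propanoate
Conditions: EDC·HCl, DMAP, CH2Cl2, 0 °C
Reagents that add atoms: none
Why: Carbodiimide (Steglich) esterification, which should acylate the primary C19 hydroxyl in preference to the more hindered secondary C3 hydroxyl.

Step 12
Reactants: 19 [(1S,2RS,5R,6S,8S)-8-(tert-butyldimethylsilyloxy)-5-ethenyl-2-hydroxy-1,5,6-trimethyl-1,2,3,4,5,6,7,8-octahydronaphthalen-1-yl]methyl 3-[4-(tert-butyldimethylsilyloxy)phenyl]propanoate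
Product: 20 [(1S,5R,6S,8S)-8-(tert-butyldimethylsilyloxy)-5-ethenyl-1,5,6-trimethyl-2-oxo-1,2,3,4,5,6,7,8-octahydronaphthalen-1-yl]methyl 3-[4-(tert-butyldimethylsilyloxy)phenyl]propanoate
Conditions: Dess–Martin periodinane, NaHCO3, CH2Cl2, 0 °C → rt
Reagents that add atoms: none
Why: Dess–Martin oxidation returns C3 to the ketone; the β-acyloxy ketone cannot eliminate because C4 is quaternary.

Step 13
Reactants: 20 [(1S,5R,6S,8S)-8-(tert-butyldimethylsilyloxy)-5-ethenyl-1,5,6-trimethyl-2-oxo-1,2,3,4,5,6,7,8-octahydronaphthalen-1-yl]methyl 3-[4-(tert-butyldimethylsilyloxy)phenyl]propanoate; 21 4-bromofuran-2(5H)-one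
Product: 23 [(1S,5R,6S,8S)-8-(tert-butyldimethylsilyloxy)-1,5,6-trimethyl-2-oxo-5-[2-(5-oxo-2,5-dihydrofuran-3-yl)ethyl]-1,2,3,4,5,6,7,8-octahydronaphthalen-1-yl]methyl 3-[4-(tert-butyldimethylsilyloxy)phenyl]propanoate, via alkylborane 22 (not isolated)
Conditions: 9-BBN dimer, THF, 0 °C → rt; then 21, PdCl2(dppf) (5 mol%), AsPh3, aq K3PO4, DMF, rt
Reagents that add atoms: none
Why: Anti-Markovnikov hydroboration of the monosubstituted alkene with 9-BBN (the tetrasubstituted C5=C10 alkene and the hindered ketone should not react) followed by B-alkyl Suzuki–Miyaura coupling with the vinylogous acyl bromide joins C12 to C13 and completes the butenolide side chain.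

Step 14
Reactants: 23 [(1S,5R,6S,8S)-8-(tert-butyldimethylsilyloxy)-1,5,6-trimethyl-2-oxo-5-[2-(5-oxo-2,5-dihydrofuran-3-yl)ethyl]-1,2,3,4,5,6,7,8-octahydronaphthalen-1-yl]methyl 3-[4-(tert-butyldimethylsilyloxy)phenyl]propanoate
Product: 24 [(1S,5R,6S,8S)-8-hydroxy-1,5,6-trimethyl-2-oxo-5-[2-(5-oxo-2,5-dihydrofuran-3-yl)ethyl]-1,2,3,4,5,6,7,8-octahydronaphthalen-1-yl]methyl 3-(4-hydroxyphenyl)propanoate (CNP0301014.1)
Conditions: HF·pyridine, pyridine, THF, 0 °C → rt
Reagents that add atoms: none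
Why: Fluoride-mediated cleavage of both silyl ethers with buffered HF·pyridine liberates the C6 alcohol and the phenol without harming the ester, the β-acyloxy ketone or the butenolide.

Compound list
1 | (E)-2-methylbut-2-enal | C/C=C(\C)C=O | starting material
2 | (E)-3-(tert-butyldimethylsilyloxy)-N,N-dimethylbuta-1,3-dien-1-amine | CN(C)/C=C/C(=C)O[Si](C)(C)C(C)(C)C | starting material
3 | (1R,2S,6S)-4-(tert-butyldimethylsilyloxy)-2-(dimethylamino)-1,6-dimethylcyclohex-3-ene-1-carbaldehyde | C[C@H]1CC(O[Si](C)(C)C(C)(C)C)=C[C@H](N(C)C)[C@]1(C)C=O | intermediate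
4 | (1S,5S,6R)-3-(tert-butyldimethylsilyloxy)-6-ethenyl-N,N,5,6-tetramethylcyclohex-2-en-1-amine | C[C@H]1CC(O[Si](C)(C)C(C)(C)C)=C[C@H](N(C)C)[C@]1(C)C=C | intermediate
5 | (4R,5S)-4-ethenyl-4,5-dimethylcyclohex-2-en-1-one | C[C@H]1CC(=O)C=C[C@]1(C)C=C | intermediate
6 | (4R,5S)-4-ethenyl-2-iodo-4,5-dimethylcyclohex-2-en-1-one | C[C@H]1CC(=O)C(I)=C[C@]1(C)C=C | intermediate
7 | (1S,4R,5S)-4-ethenyl-2-iodo-4,5-dimethylcyclohex-2-en-1-ol | C[C@H]1C[C@H](O)C(I)=C[C@]1(C)C=C | intermediate
8 | tert-butyl{[(1S,4R,5S)-4-ethenyl-2-iodo-4,5-dimethylcyclohex-2-en-1-yl]oxy}dimethylsilane | C[C@H]1C[C@H](O[Si](C)(C)C(C)(C)C)C(I)=C[C@]1(C)C=C | intermediate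
9 | tert-butyl 2-bromopropanoate (racemic) | CC(Br)C(=O)OC(C)(C)C | starting material
10 | (1-tert-butoxy-1-oxopropan-2-yl)zinc bromide (Reformatsky reagent) | CC([Zn]Br)C(=O)OC(C)(C)C | intermediate
11 | tert-butyl (2RS)-2-[(3R,4S,6S)-6-(tert-butyldimethylsilyloxy)-3-ethenyl-3,4-dimethylcyclohex-1-en-1-yl]propanoate | C[C@H]1C[C@H](O[Si](C)(C)C(C)(C)C)C(C(C)C(=O)OC(C)(C)C)=C[C@]1(C)C=C | intermediate
12 | methyl acrylate | C=CC(=O)OC | starting material
13 | Michael adduct, present as the lithium enolate of the methyl ester arm and drawn as the neutral diester: tert-butyl 2-{(2R,3R,4S,6S)-6-(tert-butyldimethylsilyloxy)-3-ethenyl-2-(3-methoxy-3-oxopropyl)-3,4-dimethylcyclohexylidene}propanoate, arm on C10 anti to the C9 methyl group, tert-butyl ester cis to C10 | C[C@H]1C[C@H](O[Si](C)(C)C(C)(C)C)/C(=C(\C)C(=O)OC(C)(C)C)[C@H](CCC(=O)OC)[C@]1(C)C=C | intermediate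
14 | tert-butyl (1R,5R,6S,8S)-8-(tert-butyldimethylsilyloxy)-5-ethenyl-1,5,6-trimethyl-2-oxo-1,2,3,4,5,6,7,8-octahydronaphthalene-1-carboxylate | C[C@H]1C[C@H](O[Si](C)(C)C(C)(C)C)C2=C(CCC(=O)[C@]2(C)C(=O)OC(C)(C)C)[C@]1(C)C=C | intermediate
15 | (1S,2RS,5R,6S,8S)-8-(tert-butyldimethylsilyloxy)-5-ethenyl-1-(hydroxymethyl)-1,5,6-trimethyl-1,2,3,4,5,6,7,8-octahydronaphthalen-2-ol | C[C@H]1C[C@H](O[Si](C)(C)C(C)(C)C)C2=C(CCC(O)[C@]2(C)CO)[C@]1(C)C=C | intermediate
16 | 3-(4-hydroxyphenyl)propanoic acid | OC(=O)CCc1ccc(O)cc1 | starting material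
17 | tert-butyldimethylsilyl 3-[4-(tert-butyldimethylsilyloxy)phenyl]propanoate | CC(C)(C)[Si](C)(C)OC(=O)CCc1ccc(O[Si](C)(C)C(C)(C)C)cc1 | intermediate
18 | 3-[4-(tert-butyldimethylsilyloxy)phenyl]propanoic acid | OC(=O)CCc1ccc(O[Si](C)(C)C(C)(C)C)cc1 | intermediate
19 | [(1S,2RS,5R,6S,8S)-8-(tert-butyldimethylsilyloxy)-5-ethenyl-2-hydroxy-1,5,6-trimethyl-1,2,3,4,5,6,7,8-octahydronaphthalen-1-yl]methyl 3-[4-(tert-butyldimethylsilyloxy)phenyl]propanoate | C[C@H]1C[C@H](O[Si](C)(C)C(C)(C)C)C2=C(CCC(O)[C@]2(C)COC(=O)CCc2ccc(O[Si](C)(C)C(C)(C)C)cc2)[C@]1(C)C=C | intermediate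
20 | [(1S,5R,6S,8S)-8-(tert-butyldimethylsilyloxy)-5-ethenyl-1,5,6-trimethyl-2-oxo-1,2,3,4,5,6,7,8-octahydronaphthalen-1-yl]methyl 3-[4-(tert-butyldimethylsilyloxy)phenyl]propanoate | C[C@H]1C[C@H](O[Si](C)(C)C(C)(C)C)C2=C(CCC(=O)[C@]2(C)COC(=O)CCc2ccc(O[Si](C)(C)C(C)(C)C)cc2)[C@]1(C)C=C | intermediate
21 | 4-bromofuran-2(5H)-one | BrC1=CC(=O)OC1 | starting material
22 | B-alkyl-9-borabicyclo[3.3.1]nonane from hydroboration of the vinyl group of 20 (boron on C12) | C[C@H]1C[C@H](O[Si](C)(C)C(C)(C)C)C2=C(CCC(=O)[C@]2(C)COC(=O)CCc2ccc(O[Si](C)(C)C(C)(C)C)cc2)[C@]1(C)CCB1C2CCCC1CCC2 | intermediate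
23 | [(1S,5R,6S,8S)-8-(tert-butyldimethylsilyloxy)-1,5,6-trimethyl-2-oxo-5-[2-(5-oxo-2,5-dihydrofuran-3-yl)ethyl]-1,2,3,4,5,6,7,8-octahydronaphthalen-1-yl]methyl 3-[4-(tert-butyldimethylsilyloxy)phenyl]propanoate | C[C@H]1C[C@H](O[Si](C)(C)C(C)(C)C)C2=C(CCC(=O)[C@]2(C)COC(=O)CCc2ccc(O[Si](C)(C)C(C)(C)C)cc2)[C@]1(C)CCC1=CC(=O)OC1 | intermediate
24 | [(1S,5R,6S,8S)-8-hydroxy-1,5,6-trimethyl-2-oxo-5-[2-(5-oxo-2,5-dihydrofuran-3-yl)ethyl]-1,2,3,4,5,6,7,8-octahydronaphthalen-1-yl]methyl 3-(4-hydroxyphenyl)propanoate (CNP0301014.1) | C[C@H]1C[C@H](O)C2=C(CCC(=O)[C@]2(C)COC(=O)CCc2ccc(O)cc2)[C@]1(C)CCC1=CC(=O)OC1 | target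

Total step count: 14. Longest linear sequence: 13 steps (steps 1–9 and 11–14; step 10 is a one-step side branch).

Steps most likely to fail

1. Step 8 (Proposed new method). What may go wrong:
- enolisation of the Michael adduct toward C6 (the hydrogen there is γ to the ester and α to oxygen) instead of C10, so that ring closure places the double bond at C5=C6;
- α-addition to the acrylate without turnover;
- anionic oligomerisation of the acrylate.

Fallback (known reactions only; the C1–C10 bond and the alkene position are fixed before the Claisen closure). It sets out from 5 and comes back to the route at 14. Copper-catalysed conjugate addition of the zinc homoenolate Zn(CH2CH2CO2Et)2 (from [(1-ethoxycyclopropyl)oxy]trimethylsilane and ZnCl2; CuBr·SMe2, TMSCl, HMPA, THF) to 5 should give the silyl enol ether ethyl 3-[(1S,5S,6R)-6-ethenyl-5,6-dimethyl-3-(trimethylsilyloxy)cyclohex-2-en-1-yl]propanoate F1. Saegusa–Ito oxidation (Pd(OAc)2, MeCN) returns the unsaturation and gives ethyl 3-[(5S,6R)-6-ethenyl-5,6-dimethyl-3-oxocyclohex-1-en-1-yl]propanoate F2. α-Iodination (iodine, trimethylsilyl azide, then pyridine) gives the iodoenone ethyl 3-[(5S,6R)-6-ethenyl-2-iodo-5,6-dimethyl-3-oxocyclohex-1-en-1-yl]propanoate F3. CBS reduction as in step 5 gives the alcohol ethyl 3-[(3S,5S,6R)-6-ethenyl-3-hydroxy-2-iodo-5,6-dimethylcyclohex-1-en-1-yl]propanoate F4, and silylation as in step 6 gives its TBS ether ethyl 3-[(3S,5S,6R)-3-(tert-butyldimethylsilyloxy)-6-ethenyl-2-iodo-5,6-dimethylcyclohex-1-en-1-yl]propanoate F5. Reformatsky–Negishi coupling with 10 as in step 7 gives the diester tert-butyl (2RS)-2-[(3R,4S,6S)-6-(tert-butyldimethylsilyloxy)-2-(3-ethoxy-3-oxopropyl)-3-ethenyl-3,4-dimethylcyclohex-1-en-1-yl]propanoate F6. In F6 only C4–H is both α to an ester and allylic, so LDA (THF, −78 → 0 °C) should enolise there and close ring A by an ordinary Dieckmann condensation onto the ethyl ester to give 14, with the same control of C4 by the C6 silyloxy group.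

2. Step 1. What may go wrong: slow cycloaddition and loss of facial selectivity, because the enal carries a β-methyl group in addition to the α-substituent for which this catalysis is established.

Fallback (auxiliary control in place of catalyst control). It sets out from 1 and comes back at 5. 4-Methoxybut-3-en-2-one is condensed with (2S,5S)-2,5-diphenylpyrrolidine to the vinylogous amide (E)-4-[(2S,5S)-2,5-diphenylpyrrolidin-1-yl]but-3-en-2-one F7. O-Silylation (KHMDS, TBSCl, THF, −78 °C) gives the chiral diene (2S,5S)-1-[(E)-3-(tert-butyldimethylsilyloxy)buta-1,3-dien-1-yl]-2,5-diphenylpyrrolidine F8. Thermal Diels–Alder reaction of F8 with 1 (toluene, rt) should give, under control of the C2-symmetric amine, the aldehyde (1R,2S,6S)-4-(tert-butyldimethylsilyloxy)-2-[(2S,5S)-2,5-diphenylpyrrolidin-1-yl]-1,6-dimethylcyclohex-3-ene-1-carbaldehyde F9. Methylenation as in step 2 gives (2S,5S)-1-[(1S,5S,6R)-3-(tert-butyldimethylsilyloxy)-6-ethenyl-5,6-dimethylcyclohex-2-en-1-yl]-2,5-diphenylpyrrolidine F10, and aq HF in MeCN releases the auxiliary and gives 5. The auxiliary enantiomer named is assumed to give the sense shown; the other enantiomer is used otherwise.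

3. Step 5. What may go wrong: erosion of facial selectivity by mismatched double stereodifferentiation, since the ring is expected to favour axial hydride delivery, opposite to the catalyst.

Fallback (substrate-controlled reduction followed by inversion). It sets out from 6 and comes back at 7. Luche reduction (NaBH4, CeCl3·7H2O, MeOH, −78 °C) should give the C1 epimer (1R,4R,5S)-4-ethenyl-2-iodo-4,5-dimethylcyclohex-2-en-1-ol F11. Mitsunobu reaction (4-nitrobenzoic acid, PPh3, DIAD, THF) inverts C1 to the ester (1S,4R,5S)-4-ethenyl-2-iodo-4,5-dimethylcyclohex-2-en-1-yl 4-nitrobenzoate F12; SN2′ attack is blocked by the quaternary neighbour. Methanolysis (K2CO3, MeOH) gives 7.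

Further compounds
F1 | step 8 | ethyl 3-[(1S,5S,6R)-6-ethenyl-5,6-dimethyl-3-(trimethylsilyloxy)cyclohex-2-en-1-yl]propanoate | C[C@H]1CC(O[Si](C)(C)C)=C[C@H](CCC(=O)OCC)[C@]1(C)C=C
F2 | step 8 | ethyl 3-[(5S,6R)-6-ethenyl-5,6-dimethyl-3-oxocyclohex-1-en-1-yl]propanoate | C[C@H]1CC(=O)C=C(CCC(=O)OCC)[C@]1(C)C=C
F3 | step 8 | ethyl 3-[(5S,6R)-6-ethenyl-2-iodo-5,6-dimethyl-3-oxocyclohex-1-en-1-yl]propanoate | C[C@H]1CC(=O)C(I)=C(CCC(=O)OCC)[C@]1(C)C=C
F4 | step 8 | ethyl 3-[(3S,5S,6R)-6-ethenyl-3-hydroxy-2-iodo-5,6-dimethylcyclohex-1-en-1-yl]propanoate | C[C@H]1C[C@H](O)C(I)=C(CCC(=O)OCC)[C@]1(C)C=C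
F5 | step 8 | ethyl 3-[(3S,5S,6R)-3-(tert-butyldimethylsilyloxy)-6-ethenyl-2-iodo-5,6-dimethylcyclohex-1-en-1-yl]propanoate | C[C@H]1C[C@H](O[Si](C)(C)C(C)(C)C)C(I)=C(CCC(=O)OCC)[C@]1(C)C=C
F6 | step 8 | tert-butyl (2RS)-2-[(3R,4S,6S)-6-(tert-butyldimethylsilyloxy)-2-(3-ethoxy-3-oxopropyl)-3-ethenyl-3,4-dimethylcyclohex-1-en-1-yl]propanoate | C[C@H]1C[C@H](O[Si](C)(C)C(C)(C)C)C(C(C)C(=O)OC(C)(C)C)=C(CCC(=O)OCC)[C@]1(C)C=C
F7 | step 1 | (E)-4-[(2S,5S)-2,5-diphenylpyrrolidin-1-yl]but-3-en-2-one | CC(=O)/C=C/N1[C@H](c2ccccc2)CC[C@H]1c1ccccc1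
F8 | step 1 | (2S,5S)-1-[(E)-3-(tert-butyldimethylsilyloxy)buta-1,3-dien-1-yl]-2,5-diphenylpyrrolidine | C=C(O[Si](C)(C)C(C)(C)C)/C=C/N1[C@H](c2ccccc2)CC[C@H]1c1ccccc1
F9 | step 1 | (1R,2S,6S)-4-(tert-butyldimethylsilyloxy)-2-[(2S,5S)-2,5-diphenylpyrrolidin-1-yl]-1,6-dimethylcyclohex-3-ene-1-carbaldehyde | C[C@H]1CC(O[Si](C)(C)C(C)(C)C)=C[C@H](N2[C@H](c3ccccc3)CC[C@H]2c2ccccc2)[C@]1(C)C=O
F10 | step 1 | (2S,5S)-1-[(1S,5S,6R)-3-(tert-butyldimethylsilyloxy)-6-ethenyl-5,6-dimethylcyclohex-2-en-1-yl]-2,5-diphenylpyrrolidine | C[C@H]1CC(O[Si](C)(C)C(C)(C)C)=C[C@H](N2[C@H](c3ccccc3)CC[C@H]2c2ccccc2)[C@]1(C)C=C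
F11 | step 5 | (1R,4R,5S)-4-ethenyl-2-iodo-4,5-dimethylcyclohex-2-en-1-ol | C[C@H]1C[C@@H](O)C(I)=C[C@]1(C)C=C
F12 | step 5 | (1S,4R,5S)-4-ethenyl-2-iodo-4,5-dimethylcyclohex-2-en-1-yl 4-nitrobenzoate | C[C@H]1C[C@H](OC(=O)c2ccc(cc2)[N+](=O)[O-])C(I)=C[C@]1(C)C=C
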